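## Analysis of the target

The target is a flavonol, a 2-aryl-4H-chromen-4-one. Ring A (C4a to C8a, oxygens on C5 and C7) is fused to the 4-pyranone ring C (O1, C2, C3, C4), and ring B, oxygenated at C3' and C4', sits on C2. There is no stereocentre, so the problem is one of telling five oxygens apart: O3 carries an acetyl group, O7, O3' and O4' carry hydrogen sulfate groups, and the 5-OH is free. The aryl sulfate monoesters are strongly acidic, very polar and easily hydrolysed, so they can only be introduced last. The 3-acetate is the ester of an acidic enol and is cleaved readily by bases and nucleophilic solvents. Two features help: the 5-OH is held by a six-membered hydrogen bond to the C4 carbonyl and is the least reactive hydroxyl of the nucleus, and the three oxygens to be sulfated can share one protecting group that is removed without base. The difficulty is therefore to build ring C so that the 3-OH emerges as the only reactive hydroxyl while O7, O3' and O4' are masked alike. The strategy rests on the position of C4: this carbonyl carbon lies between C4a of ring A and the oxygen-bearing C3, so it can be supplied as carbon monoxide between a ring A aryl iodide, whose iodinated carbon is flanked by two identical protected oxygens, and the enolate carbon of a ring B ketone that already carries O3.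

## Retrosynthetic reasoning

**18 to 17.** The three S–O bonds at O7, O3' and O4' are cut first. Sulfate monoesters tolerate neither chromatography on silica nor organometallic or acidic steps, so nothing else can follow them. The forward step has to sulfate three phenols of 17, both catechol oxygens included, and leave the chelated 5-OH and the 3-acetate alone.

**17 to 16.** The three benzylic C–O bonds at O7, O3' and O4' are cut. One common group on exactly the oxygens that will be sulfated means a single unmasking step, and hydrogenolysis is neutral, which the base-labile 3-acetate requires.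

**16 to 15.** The acyl C–O bond at O3 is cut. In 15 only the 3-OH and the 5-OH are free, and the 5-OH is deactivated by chelation, so the forward acetylation needs no further protecting group.

**15 to 7, 12 and 13, by way of 14.** Ring C is opened at O1–C2, giving the 2-alkoxy-1,3-diketone 14, and 14 is cut on both sides of C4, at C4a–C4 and C3–C4.
- The cut is made here because C4 is a lone carbonyl carbon between an arene carbon and an enolisable carbon, which is the pattern a carbonylative coupling assembles from an aryl iodide, carbon monoxide 13 and a ketone.
- The gain is convergence. Ring A arrives as iodide 7 with all its oxygens in place, and ring B arrives with C2, C3 and O3 as ketone 12.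
- In 7 the two oxygens next to the C–I bond carry the same acid-labile acetal group. Either can become O1 and the other becomes the 5-OH, so ring closure has no regiochemical choice.
- The forward reaction must insert 13 between 7 and the enolate carbon of 12 under a zerovalent palladium catalyst. Acid in the same flask must then remove the three acetal groups and close ring C by cyclodehydration.

**7 to 6, 4, 2 and 1.**
- The benzyl ether of 7 is cut to phenol 6.
- The C5–O bond of 6 is traced to a C–H bond of iodide 4. C5 is the only ring position of 4 without an ortho substituent, so a sterically governed C–H borylation followed by oxidation can only place the oxygen there.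
- The C–I bond of 4 is traced to the C2–H bond of bis-acetal 2, which is the one position flanked by two directing acetal groups.
- Bis-acetal 2 comes from diphenol 1.
- This order fixes every regiochemical question by substrate structure. Monobenzylation of a symmetric triphenol followed by metalation of the benzyl ether was set aside: the first step is statistical and open to C-alkylation, and the second faces three activated ring positions and an acidic benzylic CH2.

**12 to 11, 9 and 8.** The acetal on O3 is cut to α-hydroxy ketone 11, the α-C–O bond of 11 is traced to the methyl group of ketone 9, and the two benzyl ethers of 9 go back to the catechol ketone 8. Bringing O3 in at the ketone stage avoids any late oxidation of the finished pyranone.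

## Alternatives that were turned down

**Alternative 1:** thermal condensation of phloroglucinol with a ketoester.
- Disconnection: C4–C4a and O1–C2, pairing unprotected phloroglucinol A2 with ethyl 2-(benzyloxy)-3-(2,2-diphenyl-1,3-benzodioxol-5-yl)-3-oxopropanoate A3.
- Forward key step: the two are heated without catalyst (a Mentzer-type pyrone synthesis). The ester acylates the electron-rich ring of A2, a neighbouring phenol adds to the ketone, and alcohol and water are lost to give 3-(benzyloxy)-2-(2,2-diphenyl-1,3-benzodioxol-5-yl)-5,7-dihydroxychromen-4-one A1.
- For it: A2 needs no protection, its threefold symmetry removes any regiochemical question on ring A, no metal or gas is needed, and the flavonol core is reached in fewer steps than in the chosen route. On step count to the core this alternative is stronger.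
- Against it: uncatalysed ester acylation needs temperatures above 200 °C, which put the benzyl ether, the ketal and the 1,3-dicarbonyl unit of A3 at risk. If the phenol adds to the ketone first, a 4-arylcoumarin results.
- Against it for this target: A1 has the protection pattern reversed. O3 is masked and O7 is free, whereas the target needs O3 unmasked alone and O7 masked together with O3' and O4'. Hydrogenolysis of A1 would expose O3 together with the catechol, so protecting-group exchanges would be needed and the step advantage is lost.
- Comparison: the chosen strategy is longer up to the core but delivers 15, whose protecting groups already match the target.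

**Alternative 2:** closure of ring C by fluorine displacement.
- Disconnection: O1–C8a, leading to 1-[3,4-bis(benzyloxy)phenyl]-2-(4-methoxybenzyloxy)-3-(2,4,6-trifluorophenyl)propane-1,3-dione A5.
- Forward key step: with a carbonate base the enolate oxygen of A5 displaces an ortho fluorine activated by the adjacent acyl group, giving 2-[3,4-bis(benzyloxy)phenyl]-5,7-difluoro-3-(4-methoxybenzyloxy)chromen-4-one A4.
- For it: the intramolecular displacement is dependable and needs no transition metal. The 4-methoxybenzyl group on O3 is orthogonal to the benzyl ethers, so the 3-OH could be freed without relying on the low reactivity of the 5-OH. On that point this alternative is stronger.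
- Against it: A4 carries fluorine where the target has oxygen. C5 and C7 would need two further displacements by alkoxides, and both positions are activated by the C4 carbonyl. They would have to be told apart, since O7 must end as a sulfate and O5 as a free hydroxyl. Hard alkoxides can also open the pyranone at C2.
- Against it: A5 itself needs C-acylation of an α-alkoxy ketone enolate by a doubly ortho-substituted benzoyl donor, the same bond the chosen route forms catalytically, so nothing is saved there.
- Comparison: the chosen strategy has every ring A oxygen in place before the key step and needs no late exchange on the finished heterocycle.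

**Alternative 3:** aryne insertion into an arylpropiolic acid.
- Disconnection: O1–C8a, C4a–C4 and O1–C2 in one operation, from 3,5-bis(benzyloxy)benzyne A7 and 3-[3,4-bis(benzyloxy)phenyl]prop-2-ynoic acid A8.
- Forward key step: fluoride releases A7. The carboxylate oxygen of A8 adds at the aryne carbon remote from the alkoxy group, the aryl anion takes over the acyl group, and the freed phenoxide adds to the ynone to give 5,7,3',4'-tetrakis(benzyloxy)flavone A6.
- For it: three bonds form under mild conditions without carbon monoxide, and the regiochemistry is set by the polarisation of the alkoxy aryne. With O5 benzylated in A6, a later acetylation at O3 would have no competitor. On both points this alternative is stronger.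
- Against it: A6 has hydrogen at C3. The oxygen that carries the acetate would have to be introduced afterwards by oxidising an electron-rich flavone. The silyl triflate precursor of A7 takes several steps, and the final phenoxide addition can also close the five-membered ring to an aurone.
- Comparison: the chosen strategy brings O3 in with ketone 12 and needs no oxidation after ring formation. It pays with a catalytic step that uses a gas and a hindered iodide.

Key step: step 8

Assumption: the target is drawn as the neutral tris(hydrogen sulfate). It is taken to be handled as its pyridinium or sodium salt and brought to the drawn acid form by cold ion exchange directly before use.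

## Route

Step 1
Reactants: 1 resorcinol
Product: 2 1,3-bis(methoxymethoxy)benzene
Conditions: NaH, MOMCl, DMF, 0 °C → rt
Reagents that add atoms: chloromethyl methyl ether, COCCl
Why: Double O-alkylation of the diphenoxide by the α-chloro ether (Williamson-type acetal formation); the hard oxocarbenium-like electrophile should react at oxygen, not carbon.

Step 2
Reactants: 2 1,3-bis(methoxymethoxy)benzene
Product: 4 2-iodo-1,3-bis(methoxymethoxy)benzene, via aryllithium 3 (not isolated)
Conditions: n-BuLi, THF, 0 °C; then I2, −78 °C → rt
Reagents that add atoms: iodine, II
Why: Directed ortho-metalation: both acetal groups coordinate the base and acidify C2–H, so deprotonation should occur only between them, and iodine traps aryllithium 3.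

Step 3
Reactants: 4 2-iodo-1,3-bis(methoxymethoxy)benzene
Product: 6 4-iodo-3,5-bis(methoxymethoxy)phenol, via aryl pinacol boronate 5 (not isolated)
Conditions: [Ir(OMe)(cod)]2 (cat.), 4,4'-di-tert-butyl-2,2'-bipyridine (cat.), B2pin2, THF, 60 °C; then NaOH, H2O2, H2O, 0 °C → rt
Reagents that add atoms: hydrogen peroxide, OO (the phenol oxygen); bis(pinacolato)diboron, CC1(C)OB(OC1(C)C)B1OC(C)(C)C(C)(C)O1 (boron held only by intermediate 5)
Why: Iridium-catalysed C–H borylation is sterically governed and C5 is the only C–H without an ortho substituent; the C–I bond, shielded by two ortho acetal groups, should be left alone, and basic peroxide then converts C–B into C–O at the same carbon (one-flask borylation–oxidation).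

Step 4
Reactants: 6 4-iodo-3,5-bis(methoxymethoxy)phenol
Product: 7 5-(benzyloxy)-2-iodo-1,3-bis(methoxymethoxy)benzene
Conditions: BnBr, K2CO3, DMF, rt
Reagents that add atoms: benzyl bromide, BrCc1ccccc1
Why: Williamson ether synthesis on the only free phenol; the acetals and the aryl iodide are inert to carbonate base.

Step 5
Reactants: 8 3',4'-dihydroxyacetophenone
Product: 9 3',4'-bis(benzyloxy)acetophenone
Conditions: BnBr, K2CO3, DMF, 60 °C
Reagents that add atoms: benzyl bromide, BrCc1ccccc1
Why: Double Williamson etherification of the catechol; the phenoxides are far more nucleophilic than the ketone enolate under carbonate base.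

Step 6
Reactants: 9 3',4'-bis(benzyloxy)acetophenone
Product: 11 1-[3,4-bis(benzyloxy)phenyl]-2-hydroxyethan-1-one, via hydroxy dimethyl acetal 10 (not isolated)
Conditions: PhI(OAc)2, KOH, MeOH, 0 °C → rt; then 2 M HCl, THF, rt
Reagents that add atoms: water, O (the new carbonyl oxygen on acetal hydrolysis); methanol, CO (the two methoxy groups of intermediate 10 only)
Why: Moriarty α-hydroxylation of a methyl ketone: the enolate is bound to trivalent iodine at carbon, methoxide adds to the carbonyl, loss of iodobenzene gives a methoxy epoxide that opens to acetal 10, and aqueous acid returns the ketone.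

Step 7
Reactants: 11 1-[3,4-bis(benzyloxy)phenyl]-2-hydroxyethan-1-one
Product: 12 1-[3,4-bis(benzyloxy)phenyl]-2-(methoxymethoxy)ethan-1-one
Conditions: MOMCl, i-Pr2NEt, CH2Cl2, 0 °C → rt
Reagents that add atoms: chloromethyl methyl ether, COCCl
Why: Acetal protection of a primary alcohol under mild amine base, which avoids enolisation and self-condensation of the α-hydroxy ketone.

Step 8
Reactants: 7 5-(benzyloxy)-2-iodo-1,3-bis(methoxymethoxy)benzene; 12 1-[3,4-bis(benzyloxy)phenyl]-2-(methoxymethoxy)ethan-1-one; 13 carbon monoxide
Product: 15 7,3',4'-tri-O-benzylquercetin, via 2-(methoxymethoxy)-1,3-diketone 14 (not isolated)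
Conditions: Pd(dba)2 (5 mol %), 1,3-bis(diphenylphosphino)propane (6 mol %), MgCl2, Et3N, CO (3 bar), 1,4-dioxane, 80 °C; then vent, HCl/MeOH, 60 °C
Reagents that add atoms: none
Why: Oxidative addition of the C–I bond of 7 to zerovalent palladium (from Pd(dba)2 and the bisphosphine) and migratory insertion of CO give an aroylpalladium iodide, forming C4a–C4. MgCl2 and Et3N enolise 12 to a magnesium enolate chelated through the ketone and α-alkoxy oxygens; it is transferred to palladium through carbon, and reductive elimination forms C3–C4 and releases diketone 14 as its magnesium diketonate. The closest known reaction type is the palladium-catalysed carbonylative α-arylation of aryl alkyl ketones with aryl iodides to 1,3-diketones, combined with magnesium-mediated soft enolisation as used for C-acylation of ketones. HCl in methanol then cleaves the three methoxymethyl acetals by transacetalisation; a freed ortho phenol adds to the ring B carbonyl (C2) in a 6-exo-trig closure to a cyclic hemiketal, and loss of water across C2–C3 gives the 4-pyranone, as in the last stage of a Baker–Venkataraman flavone synthesis. No stereocentre remains, since the C3 centre of 14 is lost on dehydration. Carbonylative coupling should win over direct arylation because CO insertion relieves crowding at the doubly ortho-substituted arylpalladium and a bisphosphine complex eliminates a hindered aryl–enolate pair only slowly. C-acylation should win over O-acylation because the enolate oxygen is tied up in the magnesium chelate. Ring closure has no regiochemical choice because the two oxygens flanking C4a are identical: one becomes O1 and the other the chelated 5-OH, while the benzyl ethers survive both stages.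

Step 9
Reactants: 15 7,3',4'-tri-O-benzylquercetin
Product: 16 3-O-acetyl-7,3',4'-tri-O-benzylquercetin
Conditions: Ac2O (1.2 equiv), pyridine, CH2Cl2, 0 °C
Reagents that add atoms: acetic anhydride, CC(=O)OC(C)=O
Why: O-acylation under mild base; the 5-OH is locked in a six-membered hydrogen bond to the C4 carbonyl and is the least nucleophilic hydroxyl of the flavone nucleus, so a slight excess of anhydride at 0 °C should esterify only the enolic 3-OH.

Step 10
Reactants: 16 3-O-acetyl-7,3',4'-tri-O-benzylquercetin
Product: 17 quercetin 3-acetate
Conditions: H2 (1 atm), 10 % Pd/C, THF–EtOAc, rt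
Reagents that add atoms: none
Why: Catalytic hydrogenolysis of aryl benzyl ethers; the ester and the pyranone double bond should be inert at one atmosphere, and the aprotic solvent avoids solvolysis of the activated 3-acetate.

Step 11
Reactants: 17 quercetin 3-acetate
Product: 18 target
Conditions: SO3·pyridine (excess), DMF–pyridine, rt → 40 °C; then sulfonic acid resin (protonated form), H2O, 0 °C
Reagents that add atoms: sulfur trioxide–pyridine complex, [O-]S(=O)(=O)[n+]1ccccc1
Why: O-sulfation of phenols by an amine–SO3 complex; the three unchelated phenols should react, the hydrogen-bonded 5-OH is the slowest position and should stay free with a controlled excess, and no base stronger than pyridine is present, which spares the acetate.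

## Compound list

1 | resorcinol (benzene-1,3-diol) | Oc1cccc(O)c1 | starting material
2 | 1,3-bis(methoxymethoxy)benzene | COCOc1cccc(OCOC)c1 | intermediate
3 | [2,6-bis(methoxymethoxy)phenyl]lithium | [Li]c1c(OCOC)cccc1OCOC | intermediate (not isolated)
4 | 2-iodo-1,3-bis(methoxymethoxy)benzene | COCOc1cccc(OCOC)c1I | intermediate
5 | 2-[4-iodo-3,5-bis(methoxymethoxy)phenyl]-4,4,5,5-tetramethyl-1,3,2-dioxaborolane | COCOc1cc(B2OC(C)(C)C(C)(C)O2)cc(OCOC)c1I | intermediate (not isolated)
6 | 4-iodo-3,5-bis(methoxymethoxy)phenol | COCOc1cc(O)cc(OCOC)c1I | intermediate
7 | 5-(benzyloxy)-2-iodo-1,3-bis(methoxymethoxy)benzene | COCOc1cc(OCc2ccccc2)cc(OCOC)c1I | intermediate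
8 | 3',4'-dihydroxyacetophenone | CC(=O)c1ccc(O)c(O)c1 | starting material
9 | 3',4'-bis(benzyloxy)acetophenone | CC(=O)c1ccc(OCc2ccccc2)c(OCc2ccccc2)c1 | intermediate
10 | 2-[3,4-bis(benzyloxy)phenyl]-2,2-dimethoxyethan-1-ol | COC(CO)(OC)c1ccc(OCc2ccccc2)c(OCc2ccccc2)c1 | intermediate (not isolated)
11 | 1-[3,4-bis(benzyloxy)phenyl]-2-hydroxyethan-1-one | O=C(CO)c1ccc(OCc2ccccc2)c(OCc2ccccc2)c1 | intermediate
12 | 1-[3,4-bis(benzyloxy)phenyl]-2-(methoxymethoxy)ethan-1-one | COCOCC(=O)c1ccc(OCc2ccccc2)c(OCc2ccccc2)c1 | intermediate
13 | carbon monoxide | [C-]#[O+] | starting material
14 | 1-[4-(benzyloxy)-2,6-bis(methoxymethoxy)phenyl]-3-[3,4-bis(benzyloxy)phenyl]-2-(methoxymethoxy)propane-1,3-dione | COCOc1cc(OCc2ccccc2)cc(OCOC)c1C(=O)C(OCOC)C(=O)c1ccc(OCc2ccccc2)c(OCc2ccccc2)c1 | intermediate (not isolated)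
15 | 7,3',4'-tri-O-benzylquercetin (7-(benzyloxy)-2-[3,4-bis(benzyloxy)phenyl]-3,5-dihydroxy-4H-chromen-4-one) | O=c1c(O)c(-c2ccc(OCc3ccccc3)c(OCc3ccccc3)c2)oc2cc(OCc3ccccc3)cc(O)c12 | intermediate
16 | 3-O-acetyl-7,3',4'-tri-O-benzylquercetin (7-(benzyloxy)-2-[3,4-bis(benzyloxy)phenyl]-5-hydroxy-4-oxo-4H-chromen-3-yl acetate) | CC(=O)Oc1c(-c2ccc(OCc3ccccc3)c(OCc3ccccc3)c2)oc2cc(OCc3ccccc3)cc(O)c2c1=O | intermediate
17 | quercetin 3-acetate (2-(3,4-dihydroxyphenyl)-5,7-dihydroxy-4-oxo-4H-chromen-3-yl acetate) | CC(=O)Oc1c(-c2ccc(O)c(O)c2)oc2cc(O)cc(O)c2c1=O | intermediate
18 | target | CC(=O)Oc1c(-c2ccc(OS(=O)(=O)O)c(OS(=O)(=O)O)c2)oc2cc(OS(=O)(=O)O)cc(O)c2c1=O | target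

## Step count and least certain steps

Total: 11 steps. Longest linear sequence: 8 steps (steps 1 to 4, then 8 to 11); the ketone branch (steps 5 to 7) joins at step 8.

**Step 8 (key step).** The aroylpalladium intermediate is flanked by two ortho substituents and may be captured too slowly by the enolate. O-acylation of the enolate, reduction of the C–I bond or direct arylation without CO could then take over. The α-alkoxy ketone may self-condense, and in the acid stage retro-Claisen cleavage of 14 by methanol could compete with ring closure.

Fallback, setting out from 7 and 12 and returning at 14: iodine–lithium exchange on 7 (n-BuLi, THF, −78 °C) would give [4-(benzyloxy)-2,6-bis(methoxymethoxy)phenyl]lithium F1, and formylation with DMF would give 4-(benzyloxy)-2,6-bis(methoxymethoxy)benzaldehyde F2. Deprotonation of 12 with lithium diisopropylamide (THF, −78 °C) would give the chelated lithium (Z)-enolate of 12 F3, which would add to F2 to give 1-[3,4-bis(benzyloxy)phenyl]-3-[4-(benzyloxy)-2,6-bis(methoxymethoxy)phenyl]-3-hydroxy-2-(methoxymethoxy)propan-1-one F4 as a mixture of diastereomers. Dess–Martin oxidation of F4 would give diketone 14, which is then treated with HCl in methanol as in the route to reach 15. This replaces the catalytic three-component step by an aldol addition and an oxidation.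

**Step 3.** The iridium boryl catalyst may engage the C–I bond instead of the C5–H bond, causing loss of iodine or borylation at C2, or iodide may slow catalyst turnover.

Fallback, setting out from 2 and returning at 7: the same borylation applied to iodine-free 2 would give 2-[3,5-bis(methoxymethoxy)phenyl]-4,4,5,5-tetramethyl-1,3,2-dioxaborolane F5, oxidised in the same flask (NaOH, H2O2) to 3,5-bis(methoxymethoxy)phenol F6. Benzylation (BnBr, K2CO3, DMF) would give 1-(benzyloxy)-3,5-bis(methoxymethoxy)benzene F7. Lithiation between the two acetal groups (n-BuLi, THF, 0 °C) would give [4-(benzyloxy)-2,6-bis(methoxymethoxy)phenyl]lithium F1, and an iodine quench would give 7. The iodine is then introduced last, so it never meets the iridium catalyst. The cost is a metalation in which the benzyl ether offers competing sites.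

**Step 11.** Sulfation of the second catechol oxygen may stall, because the first sulfate group crowds and deactivates its neighbour. The 3-acetate may be cleaved during the long reaction or the ion exchange, and the acid form may hydrolyse on concentration.

Fallback, setting out from 17 and returning at 18: 2,2,2-trichloroethyl chlorosulfate with Et3N in THF at 0 °C would give the neutral tris(2,2,2-trichloroethyl) ester of the target, F8, which can be purified on silica. Reductive removal of the trichloroethyl groups (Zn dust, HCO2NH4, DMF, rt) would give 18 as its ammonium salt, converted to the acid form as in the route. The sulfate groups are then introduced as protected diesters and unmasked under near-neutral conditions.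

**Step 6.** Enolisation of the donor-substituted ketone in methanolic KOH may be incomplete, the electron-rich ring may be oxidised by the trivalent iodine reagent, and the α-hydroxy ketone may self-condense during acetal hydrolysis.

Fallback, setting out from 9 and returning at 11: α-bromination (CuBr2, EtOAc–CHCl3, reflux) would give 2-bromo-1-[3,4-bis(benzyloxy)phenyl]ethan-1-one F9. Displacement with HCO2Na in aqueous ethanol at reflux would give 2-[3,4-bis(benzyloxy)phenyl]-2-oxoethyl formate F10, which hydrolyses under the same conditions to 11.

## Further compounds

F1 | step 8 | [4-(benzyloxy)-2,6-bis(methoxymethoxy)phenyl]lithium | [Li]c1c(OCOC)cc(OCc2ccccc2)cc1OCOC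
F2 | step 8 | 4-(benzyloxy)-2,6-bis(methoxymethoxy)benzaldehyde | COCOc1cc(OCc2ccccc2)cc(OCOC)c1C=O
F3 | step 8 | lithium (Z)-enolate of 12 | [Li]O/C(=C\OCOC)c1ccc(OCc2ccccc2)c(OCc2ccccc2)c1
F4 | step 8 | 1-[3,4-bis(benzyloxy)phenyl]-3-[4-(benzyloxy)-2,6-bis(methoxymethoxy)phenyl]-3-hydroxy-2-(methoxymethoxy)propan-1-one (mixture of diastereomers) | COCOc1cc(OCc2ccccc2)cc(OCOC)c1C(O)C(OCOC)C(=O)c1ccc(OCc2ccccc2)c(OCc2ccccc2)c1
F5 | step 3 | 2-[3,5-bis(methoxymethoxy)phenyl]-4,4,5,5-tetramethyl-1,3,2-dioxaborolane | COCOc1cc(OCOC)cc(B2OC(C)(C)C(C)(C)O2)c1
F6 | step 3 | 3,5-bis(methoxymethoxy)phenol | COCOc1cc(O)cc(OCOC)c1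
F7 | step 3 | 1-(benzyloxy)-3,5-bis(methoxymethoxy)benzene | COCOc1cc(OCc2ccccc2)cc(OCOC)c1
F8 | step 11 | 7,3',4'-tris(2,2,2-trichloroethyl) ester of the target | CC(=O)Oc1c(-c2ccc(OS(=O)(=O)OCC(Cl)(Cl)Cl)c(OS(=O)(=O)OCC(Cl)(Cl)Cl)c2)oc2cc(OS(=O)(=O)OCC(Cl)(Cl)Cl)cc(O)c2c1=O
F9 | step 6 | 2-bromo-1-[3,4-bis(benzyloxy)phenyl]ethan-1-one | O=C(CBr)c1ccc(OCc2ccccc2)c(OCc2ccccc2)c1
F10 | step 6 | 2-[3,4-bis(benzyloxy)phenyl]-2-oxoethyl formate | O=COCC(=O)c1ccc(OCc2ccccc2)c(OCc2ccccc2)c1
A1 | alternative 1 | 3-(benzyloxy)-2-(2,2-diphenyl-1,3-benzodioxol-5-yl)-5,7-dihydroxychromen-4-one | O=c1c(OCc2ccccc2)c(-c2ccc3OC(c4ccccc4)(c4ccccc4)Oc3c2)oc2cc(O)cc(O)c12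
A2 | alternative 1 | phloroglucinol | Oc1cc(O)cc(O)c1
A3 | alternative 1 | ethyl 2-(benzyloxy)-3-(2,2-diphenyl-1,3-benzodioxol-5-yl)-3-oxopropanoate | CCOC(=O)C(OCc1ccccc1)C(=O)c1ccc2OC(c3ccccc3)(c3ccccc3)Oc2c1
A4 | alternative 2 | 2-[3,4-bis(benzyloxy)phenyl]-5,7-difluoro-3-(4-methoxybenzyloxy)chromen-4-one | O=c1c(OCc2ccc(OC)cc2)c(-c2ccc(OCc3ccccc3)c(OCc3ccccc3)c2)oc2cc(F)cc(F)c12
A5 | alternative 2 | 1-[3,4-bis(benzyloxy)phenyl]-2-(4-methoxybenzyloxy)-3-(2,4,6-trifluorophenyl)propane-1,3-dione | O=C(c1ccc(OCc2ccccc2)c(OCc2ccccc2)c1)C(OCc1ccc(OC)cc1)C(=O)c1c(F)cc(F)cc1F
A6 | alternative 3 | 5,7,3',4'-tetrakis(benzyloxy)flavone | O=c1cc(-c2ccc(OCc3ccccc3)c(OCc3ccccc3)c2)oc2cc(OCc3ccccc3)cc(OCc3ccccc3)c12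
A7 | alternative 3 | 3,5-bis(benzyloxy)benzyne | C1#CC(OCc2ccccc2)=CC(OCc2ccccc2)=C1
A8 | alternative 3 | 3-[3,4-bis(benzyloxy)phenyl]prop-2-ynoic acid | O=C(O)C#Cc1ccc(OCc2ccccc2)c(OCc2ccccc2)c1
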